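**Plan**

1. Numbering used throughout: C1 = CHO, C2 = its α-carbon, C3 = CH2OH; ring B = C6 (CH carrying the hydroxypropyl chain C5–C3), C7 (alkylidene carbon), C8, C9, C10 (C(OH)CH3), C11 (quaternary carbon); C12–C17 = dienyl chain; ring A = the trimethyl-methylidene cyclohexane (C18 = CH on the chain, C22 = CHCH3).
2. Cuts: C15–C16 (sp2–sp2) and C13–C14 (sp3–sp2) release a ring A alkyne, a bromo-iodo-propene linchpin and a ring B vinyl ester; ring B is opened at C9–C10; the open chain is cut at C7–C8 (enol tosylate coupling), at C2–C7 (β-keto ester) and at C6–C11 ([3,3] shift).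
3. Forward: ring A from (S)-3-methylcyclohexanone (gem-dimethylation, alkynyl addition with 1,3-carbonyl transposition, reductive alkene transposition); chain C1–C13 by Ireland–Claisen rearrangement, C-acylation, (E)-enol tosylate and Negishi coupling; ring B by samarium Barbier closure of C9 onto the C10 methyl ketone; then B-alkyl Suzuki coupling, hydrozirconation–Negishi coupling, ester-to-enal adjustment and desilylation.
4. Feature that allows the ring-closing event: C10 of ring B is a tertiary carbinol carbon bearing CH3 next to the quaternary C11, i.e. a latent methyl ketone that cannot enolise towards C11 and lies 1,6 to C9 along C10–C11–C6–C7–C8–C9. The (Z)-tetrasubstituted C2=C7 alkylidene holds the C6 chain axial (allylic 1,3-strain) and keeps C1 out of reach of C9, so the closure completes the C6/C11/C10 triad in one event.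
5. Stereochemistry: C22 from the starting ketone; C18 from suprafacial hydrogen delivery in the diazene step; C6 and C11 from the chair Ireland–Claisen under a chiral boron controller; C2=C7 (Z) from the (E)-enol tosylate with retention; C10 in the key step by substrate control; C14=C15 and C16=C17 from anti iodobromination and syn hydrozirconation.

Key step: step 20

Assumption: the (R,R)-bromoborane of step 12 is taken to be the antipode that gives the (2S,3S)-configured Claisen acid; if the sense of induction is the opposite, the (S,S)-reagent is used and nothing else changes.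

**Ring A alkyne (steps 1–6)**

Step 1
Reactants: 1 (S)-3-methylcyclohexanone
Product: 2 (2Z,5S)-2-(hydroxymethylidene)-5-methylcyclohexan-1-one
Conditions: HCO2Et, NaH, EtOH (cat.), Et2O, 0 °C → rt; aq. HCl
Reagents that add atoms: ethyl formate, O=COCC
Why: Crossed Claisen condensation (formylation) should occur at the α-carbon remote from the methyl-bearing centre and is driven by the β-keto aldehyde enolate; the stereocentre is not enolisable.

Step 2
Reactants: 2 hydroxymethylidene ketone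
Product: 3 (2E,5S)-5-methyl-2-[(propan-2-yloxy)methylidene]cyclohexan-1-one
Conditions: i-PrI, K2CO3, DMF, rt
Reagents that add atoms: 2-iodopropane, CC(C)I
Why: O-alkylation of the enolised β-keto aldehyde installs the isopropoxymethylene blocking group, which also carries the future exocyclic methylidene carbon.

Step 3
Reactants: 3 isopropoxymethylene ketone
Product: 4 (3S,6E)-2,2,3-trimethyl-6-[(propan-2-yloxy)methylidene]cyclohexan-1-one
Conditions: KOt-Bu (2.5 equiv), MeI (excess), t-BuOH/THF, 0 °C → rt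
Reagents that add atoms: iodomethane, CI
Why: Exhaustive enolate methylation at the only enolisable α-carbon left by the blocking group builds the gem-dimethyl carbon beside the stereocentre.

Step 4
Reactants: 4 blocked trimethyl ketone
Product: 6 (4S)-2-ethynyl-3,3,4-trimethylcyclohex-1-ene-1-carbaldehyde, via tertiary carbinol 5 (not isolated)
Conditions: HC≡CMgBr (3 equiv), THF, 0 °C → rt; then 1 M HCl, THF, rt
Reagents that add atoms: ethynylmagnesium bromide, C#C[Mg]Br; water, O
Why: 1,2-Addition to the vinylogous ester followed by acid-mediated 1,3-carbonyl transposition (Stork–Danheiser type, the classical route from 2-alkoxymethylene-6,6-dimethylcyclohexanones to cyclocitral-type enals) should give the 2-alkynyl enal.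

Step 5
Reactants: 6 enynal
Product: 7 (E)-tosylhydrazone of 6
Conditions: TsNHNH2, EtOH, rt
Reagents that add atoms: 4-methylbenzenesulfonohydrazide, Cc1ccc(cc1)S(=O)(=O)NN
Why: Hydrazone condensation at the only carbonyl group sets up the reductive alkene transposition.

Step 6
Reactants: 7 tosylhydrazone
Product: 9 (1S,3S)-1-ethynyl-2,2,3-trimethyl-6-methylidenecyclohexane, via allylic diazene 8 (not isolated)
Conditions: catecholborane, CHCl3, 0 °C; then NaOAc·3H2O, reflux
Reagents that add atoms: none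
Why: Catecholborane reduction of the unsaturated tosylhydrazone with alkene transposition: hydride adds to C=N, sulfinate leaves, and the allylic diazene loses N2 in a retro-ene step that moves the double bond exocyclic and delivers hydrogen to C18 anti to the pseudo-axial methyl of the neighbouring gem-dimethyl carbon, which should give the cis relation of the ethynyl and C22 methyl groups.

**Side-chain partners (steps 7–8)**

Step 7
Reactants: 10 δ-valerolactone
Product: 13 5-[(tert-butyldiphenylsilyl)oxy]pentanoic acid, via potassium 5-hydroxypentanoate 11 (not isolated), via bis-silyl ester 12 (not isolated)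
Conditions: KOH, MeOH/H2O, rt, evaporate; t-BuPh2SiCl (2.2 equiv), imidazole, DMF, rt; then K2CO3, MeOH/H2O, rt; dilute acid
Reagents that add atoms: potassium hydroxide, [K+].[OH-]; tert-butyl(chloro)diphenylsilane, CC(C)(C)[Si](Cl)(c1ccccc1)c1ccccc1
Why: Lactone saponification, double silylation and selective hydrolysis of the labile silyl ester is a standard way to an ω-silyloxy acid.

Step 8
Reactants: 14 propyne
Product: 15 (E)-2-bromo-1-iodoprop-1-ene
Conditions: IBr, CH2Cl2, −78 → 0 °C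
Reagents that add atoms: iodine monobromide, IBr
Why: Electrophilic anti-iodobromination of the terminal alkyne places iodine on the terminal carbon and bromine trans to it on the internal carbon.

**Chain C1–C13, ring B and end game (steps 9–25)**

Step 9
Reactants: 16 (S)-but-3-yn-2-ol
Product: 17 triethyl{[(2S)-but-3-yn-2-yl]oxy}silane
Conditions: Et3SiCl, imidazole, CH2Cl2, 0 °C
Reagents that add atoms: chlorotriethylsilane, CC[Si](Cl)(CC)CC
Why: Silylation masks the future C10 oxygen as an acid-labile ether; its stereocentre is a temporary helper that is oxidised away in step 19.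

Step 10
Reactants: 17 silyl ether
Product: 19 (2E,4S)-3-methyl-4-[(triethylsilyl)oxy]pent-2-en-1-ol, via dimethylalkenylalane 18 (not isolated)
Conditions: Me3Al, Cp2ZrCl2 (0.2 equiv), CH2Cl2, 0 °C → rt; then n-BuLi, (CH2O)n, THF, −78 °C → rt
Reagents that add atoms: trimethylaluminium, C[Al](C)C; formaldehyde (as paraformaldehyde), C=O
Why: Negishi zirconium-catalysed carboalumination adds methyl and aluminium syn across the alkyne (methyl on the internal carbon), and trapping the aluminate with formaldehyde gives the E-trisubstituted allylic alcohol.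

Step 11
Reactants: 19 allylic alcohol; 13 silyloxy acid
Product: 20 (2E,4S)-3-methyl-4-[(triethylsilyl)oxy]pent-2-en-1-yl 5-[(tert-butyldiphenylsilyl)oxy]pentanoate
Conditions: DCC, DMAP (cat.), CH2Cl2, 0 °C → rt
Reagents that add atoms: none
Why: Steglich esterification joins the two halves of the Claisen substrate under neutral conditions.

Step 12
Reactants: 20 allylic ester
Product: 22 (2S,3S,4S)-2-{3-[(tert-butyldiphenylsilyl)oxy]propyl}-3-ethenyl-3-methyl-4-[(triethylsilyl)oxy]pentanoic acid, via boron ketene acetal 21 (not isolated)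
Conditions: (4R,5R)-2-bromo-1,3-bis{[3,5-bis(trifluoromethyl)phenyl]sulfonyl}-4,5-diphenyl-1,3,2-diazaborolidine (1.3 equiv), Et3N, toluene/hexane, −78 °C; then 4 °C, several days; aqueous work-up
Reagents that add atoms: none
Why: Ireland–Claisen rearrangement of the E(O) boron enolate through a chair transition state (E-allyl unit, C11 methyl pseudo-axial, enolate chain anti to O–B) should form the C6–C11 bond with the required relative configuration and leave the vinyl group on C11, the chiral controller choosing the enolate face and the (S)-C10 centre making any minor facial isomer a separable diastereomer.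

Step 13
Reactants: 22 Claisen acid
Product: 24 ethyl (4S,5S,6S)-4-{3-[(tert-butyldiphenylsilyl)oxy]propyl}-5-ethenyl-2,5-dimethyl-3-oxo-6-[(triethylsilyl)oxy]heptanoate (C2 epimers), via acyl imidazole 23 (not isolated)
Conditions: 1,1'-carbonyldiimidazole, THF, rt; then KO2CCH(CH3)CO2Et, MgCl2, Et3N, THF, rt → 50 °C
Reagents that add atoms: potassium 3-ethoxy-2-methyl-3-oxopropanoate, [K+].[O-]C(=O)C(C)C(=O)OCC
Why: Decarboxylative Claisen condensation of the acyl imidazolide with the magnesium malonate half-ester (Masamune–Brooks reaction) gives the α-methyl β-keto ester under near-neutral conditions that should spare the C6 stereocentre.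

Step 14
Reactants: 24 β-keto ester
Product: 25 ethyl (2E,4S,5S,6S)-4-{3-[(tert-butyldiphenylsilyl)oxy]propyl}-5-ethenyl-2,5-dimethyl-3-{[(4-methylphenyl)sulfonyl]oxy}-6-[(triethylsilyl)oxy]hept-2-enoate
Conditions: TsCl, Me2N(CH2)6NMe2, MeCN, 0 °C
Reagents that add atoms: 4-methylbenzenesulfonyl chloride, Cc1ccc(cc1)S(Cl)(=O)=O
Why: Stereoselective enol tosylation of an α-substituted β-keto ester under amine-only (non-chelating) conditions should give the E-enol tosylate, with the sulfonate trans to the ester and C6 cis to it.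

Step 15
Reactants: 25 (E)-enol tosylate
Product: 26 ethyl (2Z,4R,5S,6S)-4-{3-[(tert-butyldiphenylsilyl)oxy]propyl}-3-(1,3-dioxolan-2-ylmethyl)-5-ethenyl-2,5-dimethyl-6-[(triethylsilyl)oxy]hept-2-enoate
Conditions: BrZnCH2CH(OCH2CH2O), Pd(OAc)2 (5 mol %), SPhos, THF/NMP, 60 °C
Reagents that add atoms: (1,3-dioxolan-2-ylmethyl)zinc bromide, Br[Zn]CC1OCCO1
Why: Negishi coupling of the alkenyl tosylate proceeds with retention, so the C8–C9 unit enters cis to the C2 methyl group and the tetrasubstituted alkene has the Z geometry of the target.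

Step 16
Reactants: 26 acetal ester
Product: 27 ethyl (2Z,4R,5S,6S)-4-{3-[(tert-butyldiphenylsilyl)oxy]propyl}-5-ethenyl-6-hydroxy-2,5-dimethyl-3-(2-oxoethyl)hept-2-enoate
Conditions: 2 M HCl/THF (1:4), rt
Reagents that add atoms: water, O
Why: Acid hydrolysis cleaves the dioxolane and the triethylsilyl ether in one operation while the tert-butyldiphenylsilyl ether and the ester survive; the aldehyde is reduced at once to avoid migration of the double bond.

Step 17
Reactants: 27 hydroxy aldehyde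
Product: 28 ethyl (2Z,4R,5S,6S)-4-{3-[(tert-butyldiphenylsilyl)oxy]propyl}-5-ethenyl-6-hydroxy-3-(2-hydroxyethyl)-2,5-dimethylhept-2-enoate
Conditions: NaBH4, EtOH, −20 °C
Reagents that add atoms: none
Why: Borohydride reduces the aldehyde and leaves the hindered conjugated ester alone.

Step 18
Reactants: 28 diol
Product: 29 ethyl (2Z,4R,5S,6S)-4-{3-[(tert-butyldiphenylsilyl)oxy]propyl}-5-ethenyl-6-hydroxy-3-(2-iodoethyl)-2,5-dimethylhept-2-enoate
Conditions: I2, PPh3, imidazole, CH2Cl2, 0 °C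
Reagents that add atoms: iodine, II
Why: Appel-type iodination is selective for the primary alcohol over the hindered secondary one next to the quaternary centre.

Step 19
Reactants: 29 iodo alcohol
Product: 30 ethyl (2Z,4R,5S)-4-{3-[(tert-butyldiphenylsilyl)oxy]propyl}-5-ethenyl-3-(2-iodoethyl)-2,5-dimethyl-6-oxohept-2-enoate
Conditions: Dess–Martin periodinane, NaHCO3, CH2Cl2, rt
Reagents that add atoms: none
Why: Dess–Martin oxidation unveils the C10 methyl ketone under buffered conditions that tolerate the primary iodide and removes the helper stereocentre.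

Step 20
Reactants: 30 iodo ketone
Product: 32 ethyl (2Z)-2-[(2R,3S,4S)-2-{3-[(tert-butyldiphenylsilyl)oxy]propyl}-3-ethenyl-4-hydroxy-3,4-dimethylcyclohexylidene]propanoate, via alkylsamarium 31 (not isolated)
Conditions: SmI2 (2.5 equiv), NiI2 (2 mol %), THF, −20 → 0 °C; sat. NH4Cl
Reagents that add atoms: none
Why: SmI2 reduces the primary C9–I bond in two single-electron steps (NiI2 as electron-transfer catalyst) to an alkylsamarium that adds to the C10 ketone, the closest known reaction type being the intramolecular samarium Barbier cyclisation of ω-iodo ketones to cyclohexanols. Ring B closes in the 6-exo-trig mode, C9 attacking the carbonyl carbon with the oxygen outside the new ring. C10 is set by substrate control in a chair transition state: allylic 1,3-strain with the ester-bearing substituent of the Z-alkylidene keeps the C6 chain axial, hence the C11 vinyl group axial and the C11 methyl equatorial, and the ketone should then place its oxygen, not its methyl group, in the axial position syn to the C6 chain, giving the hydroxyl cis to the C11 methyl and to the hydroxypropyl chain. The step needs attack on the ketone and not on the ester, and closure before protonation; the Z geometry holds C1 trans to C8 so that C9 cannot reach the ester, and no proton source is present. The vinyl group, the enoate (no cosolvent such as HMPA, no alcohol) and the silyl ether are expected to be inert.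

Step 21
Reactants: 32 ring B vinyl ester; 15 (E)-2-bromo-1-iodoprop-1-ene
Product: 34 ethyl (2Z)-2-[(2R,3S,4S)-3-[(3E)-4-bromopent-3-en-1-yl]-2-{3-[(tert-butyldiphenylsilyl)oxy]propyl}-4-hydroxy-3,4-dimethylcyclohexylidene]propanoate, via B-alkyl-9-BBN adduct 33 (not isolated)
Conditions: 9-BBN (2.5 equiv), THF, rt; then 15 (1.5 equiv), PdCl2(dppf) (5 mol %), AsPh3, Cs2CO3, DMF/H2O, rt
Reagents that add atoms: none
Why: Anti-Markovnikov hydroboration of the only terminal alkene and B-alkyl Suzuki–Miyaura coupling, site-selective for the more reactive, less hindered C–I bond and stereoretentive, should leave bromine trans to the new C13–C14 bond.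

Step 22
Reactants: 34 alkenyl bromide; 9 ring A alkyne
Product: 36 ethyl (2Z)-2-[(2R,3S,4S)-2-{3-[(tert-butyldiphenylsilyl)oxy]propyl}-4-hydroxy-3,4-dimethyl-3-{(3E,5E)-4-methyl-6-[(1R,3S)-2,2,3-trimethyl-6-methylidenecyclohexyl]hexa-3,5-dien-1-yl}cyclohexylidene]propanoate, via alkenylzirconocene chloride 35 (not isolated)
Conditions: 9 (1.5 equiv), Cp2Zr(H)Cl, THF, rt; then ZnCl2, 34, Pd(PPh3)4 (5 mol %), THF, 40 °C
Reagents that add atoms: none
Why: Syn hydrozirconation of the terminal alkyne (much faster than the 1,1-disubstituted alkene), transmetallation to zinc and Negishi coupling with the alkenyl bromide, each with retention, should give the (14E,16E)-diene in the presence of the ester and the hindered tertiary alcohol.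

Step 23
Reactants: 36 coupled ester
Product: 37 (2Z)-2-[(2R,3S,4S)-2-{3-[(tert-butyldiphenylsilyl)oxy]propyl}-4-hydroxy-3,4-dimethyl-3-{(3E,5E)-4-methyl-6-[(1R,3S)-2,2,3-trimethyl-6-methylidenecyclohexyl]hexa-3,5-dien-1-yl}cyclohexylidene]propan-1-ol
Conditions: (i-Bu)2AlH (3.5 equiv), CH2Cl2, −78 → 0 °C; aq. potassium sodium tartrate
Reagents that add atoms: none
Why: 1,2-Reduction of the unsaturated ester to the allylic alcohol removes the oxidation-level helper at C1; no other reducible group is present.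

Step 24
Reactants: 37 allylic alcohol
Product: 38 (2Z)-2-[(2R,3S,4S)-2-{3-[(tert-butyldiphenylsilyl)oxy]propyl}-4-hydroxy-3,4-dimethyl-3-{(3E,5E)-4-methyl-6-[(1R,3S)-2,2,3-trimethyl-6-methylidenecyclohexyl]hexa-3,5-dien-1-yl}cyclohexylidene]propanal
Conditions: MnO2 (excess), CH2Cl2, rt
Reagents that add atoms: none
Why: MnO2 oxidises only the allylic primary alcohol (the tertiary alcohol is inert, the other primary alcohol is still silylated) and should not isomerise the tetrasubstituted double bond.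

Step 25
Reactants: 38 silylated enal
Product: 39 (2Z)-2-[(2R,3S,4S)-4-hydroxy-2-(3-hydroxypropyl)-3,4-dimethyl-3-{(3E,5E)-4-methyl-6-[(1R,3S)-2,2,3-trimethyl-6-methylidenecyclohexyl]hexa-3,5-dien-1-yl}cyclohexylidene]propanal
Conditions: HF·pyridine, pyridine/THF, 0 °C → rt
Reagents that add atoms: none
Why: Buffered fluoride cleavage of the primary silyl ether liberates the C3 alcohol without touching the enal, the tertiary alcohol or the polyene.

**Compound list**

1 | (3S)-3-methylcyclohexan-1-one | C[C@H]1CCCC(=O)C1 | starting material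
2 | (2Z,5S)-2-(hydroxymethylidene)-5-methylcyclohexan-1-one | O/C=C1/CC[C@H](C)CC1=O | intermediate
3 | (2E,5S)-5-methyl-2-[(propan-2-yloxy)methylidene]cyclohexan-1-one | CC(C)O/C=C1\CC[C@H](C)CC1=O | intermediate
4 | (3S,6E)-2,2,3-trimethyl-6-[(propan-2-yloxy)methylidene]cyclohexan-1-one | CC(C)O/C=C1\CC[C@H](C)C(C)(C)C1=O | intermediate
5 | (3S,6E)-1-ethynyl-2,2,3-trimethyl-6-[(propan-2-yloxy)methylidene]cyclohexan-1-ol (C1 epimers, formed as its magnesium alkoxide) | CC(C)O/C=C1\CC[C@H](C)C(C)(C)C1(O)C#C | intermediate (not isolated)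
6 | (4S)-2-ethynyl-3,3,4-trimethylcyclohex-1-ene-1-carbaldehyde | O=CC1=C(C#C)C(C)(C)[C@@H](C)CC1 | intermediate
7 | N'-[(E)-{(4S)-2-ethynyl-3,3,4-trimethylcyclohex-1-en-1-yl}methylidene]-4-methylbenzenesulfonohydrazide | Cc1ccc(cc1)S(=O)(=O)N/N=C/C1=C(C#C)C(C)(C)[C@@H](C)CC1 | intermediate
8 | {[(4S)-2-ethynyl-3,3,4-trimethylcyclohex-1-en-1-yl]methyl}diazene | N=NCC1=C(C#C)C(C)(C)[C@@H](C)CC1 | intermediate (not isolated)
9 | (1S,3S)-1-ethynyl-2,2,3-trimethyl-6-methylidenecyclohexane (ethynyl and 3-methyl cis) | C=C1CC[C@H](C)C(C)(C)[C@@H]1C#C | intermediate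
10 | oxan-2-one (δ-valerolactone) | O=C1CCCCO1 | starting material
11 | potassium 5-hydroxypentanoate | [K+].[O-]C(=O)CCCCO | intermediate (not isolated)
12 | tert-butyldiphenylsilyl 5-[(tert-butyldiphenylsilyl)oxy]pentanoate | CC(C)(C)[Si](c1ccccc1)(c1ccccc1)OCCCCC(=O)O[Si](c1ccccc1)(c1ccccc1)C(C)(C)C | intermediate (not isolated)
13 | 5-[(tert-butyldiphenylsilyl)oxy]pentanoic acid | OC(=O)CCCCO[Si](c1ccccc1)(c1ccccc1)C(C)(C)C | intermediate
14 | propyne | CC#C | starting material
15 | (E)-2-bromo-1-iodoprop-1-ene | Br/C(C)=C/I | intermediate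
16 | (2S)-but-3-yn-2-ol | C[C@H](O)C#C | starting material
17 | triethyl{[(2S)-but-3-yn-2-yl]oxy}silane | C[C@H](O[Si](CC)(CC)CC)C#C | intermediate
18 | dimethyl{(1E,3S)-2-methyl-3-[(triethylsilyl)oxy]but-1-en-1-yl}alumane | C[C@H](O[Si](CC)(CC)CC)/C(C)=C/[Al](C)C | intermediate (not isolated)
19 | (2E,4S)-3-methyl-4-[(triethylsilyl)oxy]pent-2-en-1-ol | C[C@H](O[Si](CC)(CC)CC)/C(C)=C/CO | intermediate
20 | (2E,4S)-3-methyl-4-[(triethylsilyl)oxy]pent-2-en-1-yl 5-[(tert-butyldiphenylsilyl)oxy]pentanoate | C[C@H](O[Si](CC)(CC)CC)/C(C)=C/COC(=O)CCCCO[Si](c1ccccc1)(c1ccccc1)C(C)(C)C | intermediate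
21 | boron ketene acetal of 20 with the (4R,5R)-diazaborolidine on oxygen (E(O) enolate, alkyl chain anti to O–B) | C[C@H](O[Si](CC)(CC)CC)/C(C)=C/CO/C(OB1N(S(=O)(=O)c2cc(cc(c2)C(F)(F)F)C(F)(F)F)[C@H](c2ccccc2)[C@@H](c2ccccc2)N1S(=O)(=O)c1cc(cc(c1)C(F)(F)F)C(F)(F)F)=C\CCCO[Si](c1ccccc1)(c1ccccc1)C(C)(C)C | intermediate (not isolated)
22 | (2S,3S,4S)-2-{3-[(tert-butyldiphenylsilyl)oxy]propyl}-3-ethenyl-3-methyl-4-[(triethylsilyl)oxy]pentanoic acid | C[C@H](O[Si](CC)(CC)CC)[C@@](C)(C=C)[C@H](CCCO[Si](c1ccccc1)(c1ccccc1)C(C)(C)C)C(=O)O | intermediate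
23 | 1-[(2S,3S,4S)-2-{3-[(tert-butyldiphenylsilyl)oxy]propyl}-3-ethenyl-3-methyl-4-[(triethylsilyl)oxy]pentanoyl]-1H-imidazole | C[C@H](O[Si](CC)(CC)CC)[C@@](C)(C=C)[C@H](CCCO[Si](c1ccccc1)(c1ccccc1)C(C)(C)C)C(=O)n1ccnc1 | intermediate (not isolated)
24 | ethyl (4S,5S,6S)-4-{3-[(tert-butyldiphenylsilyl)oxy]propyl}-5-ethenyl-2,5-dimethyl-3-oxo-6-[(triethylsilyl)oxy]heptanoate (C2 epimers) | C[C@H](O[Si](CC)(CC)CC)[C@@](C)(C=C)[C@H](CCCO[Si](c1ccccc1)(c1ccccc1)C(C)(C)C)C(=O)C(C)C(=O)OCC | intermediate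
25 | ethyl (2E,4S,5S,6S)-4-{3-[(tert-butyldiphenylsilyl)oxy]propyl}-5-ethenyl-2,5-dimethyl-3-{[(4-methylphenyl)sulfonyl]oxy}-6-[(triethylsilyl)oxy]hept-2-enoate | C[C@H](O[Si](CC)(CC)CC)[C@@](C)(C=C)[C@H](CCCO[Si](c1ccccc1)(c1ccccc1)C(C)(C)C)/C(OS(=O)(=O)c1ccc(C)cc1)=C(/C)C(=O)OCC | intermediate
26 | ethyl (2Z,4R,5S,6S)-4-{3-[(tert-butyldiphenylsilyl)oxy]propyl}-3-(1,3-dioxolan-2-ylmethyl)-5-ethenyl-2,5-dimethyl-6-[(triethylsilyl)oxy]hept-2-enoate | C[C@H](O[Si](CC)(CC)CC)[C@@](C)(C=C)[C@H](CCCO[Si](c1ccccc1)(c1ccccc1)C(C)(C)C)/C(CC1OCCO1)=C(/C)C(=O)OCC | intermediate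
27 | ethyl (2Z,4R,5S,6S)-4-{3-[(tert-butyldiphenylsilyl)oxy]propyl}-5-ethenyl-6-hydroxy-2,5-dimethyl-3-(2-oxoethyl)hept-2-enoate | C[C@H](O)[C@@](C)(C=C)[C@H](CCCO[Si](c1ccccc1)(c1ccccc1)C(C)(C)C)/C(CC=O)=C(/C)C(=O)OCC | intermediate
28 | ethyl (2Z,4R,5S,6S)-4-{3-[(tert-butyldiphenylsilyl)oxy]propyl}-5-ethenyl-6-hydroxy-3-(2-hydroxyethyl)-2,5-dimethylhept-2-enoate | C[C@H](O)[C@@](C)(C=C)[C@H](CCCO[Si](c1ccccc1)(c1ccccc1)C(C)(C)C)/C(CCO)=C(/C)C(=O)OCC | intermediate
29 | ethyl (2Z,4R,5S,6S)-4-{3-[(tert-butyldiphenylsilyl)oxy]propyl}-5-ethenyl-6-hydroxy-3-(2-iodoethyl)-2,5-dimethylhept-2-enoate | C[C@H](O)[C@@](C)(C=C)[C@H](CCCO[Si](c1ccccc1)(c1ccccc1)C(C)(C)C)/C(CCI)=C(/C)C(=O)OCC | intermediate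
30 | ethyl (2Z,4R,5S)-4-{3-[(tert-butyldiphenylsilyl)oxy]propyl}-5-ethenyl-3-(2-iodoethyl)-2,5-dimethyl-6-oxohept-2-enoate | CC(=O)[C@@](C)(C=C)[C@H](CCCO[Si](c1ccccc1)(c1ccccc1)C(C)(C)C)/C(CCI)=C(/C)C(=O)OCC | intermediate
31 | alkylsamarium diiodide from 30 (SmI2 in place of I at C9) | CC(=O)[C@@](C)(C=C)[C@H](CCCO[Si](c1ccccc1)(c1ccccc1)C(C)(C)C)/C(CC[Sm](I)I)=C(/C)C(=O)OCC | intermediate (not isolated)
32 | ethyl (2Z)-2-[(2R,3S,4S)-2-{3-[(tert-butyldiphenylsilyl)oxy]propyl}-3-ethenyl-4-hydroxy-3,4-dimethylcyclohexylidene]propanoate | C=C[C@@]1(C)[C@H](CCCO[Si](c2ccccc2)(c2ccccc2)C(C)(C)C)/C(=C(/C)C(=O)OCC)CC[C@]1(C)O | intermediate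
33 | ethyl (2Z)-2-[(2R,3S,4S)-3-[2-(9-borabicyclo[3.3.1]nonan-9-yl)ethyl]-2-{3-[(tert-butyldiphenylsilyl)oxy]propyl}-4-hydroxy-3,4-dimethylcyclohexylidene]propanoate | B1(CC[C@@]2(C)[C@H](CCCO[Si](c3ccccc3)(c3ccccc3)C(C)(C)C)/C(=C(/C)C(=O)OCC)CC[C@]2(C)O)C2CCCC1CCC2 | intermediate (not isolated)
34 | ethyl (2Z)-2-[(2R,3S,4S)-3-[(3E)-4-bromopent-3-en-1-yl]-2-{3-[(tert-butyldiphenylsilyl)oxy]propyl}-4-hydroxy-3,4-dimethylcyclohexylidene]propanoate | Br/C(C)=C/CC[C@@]1(C)[C@H](CCCO[Si](c2ccccc2)(c2ccccc2)C(C)(C)C)/C(=C(/C)C(=O)OCC)CC[C@]1(C)O | intermediate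
35 | chlorobis(cyclopentadienyl){(E)-2-[(1R,3S)-2,2,3-trimethyl-6-methylidenecyclohexyl]ethenyl}zirconium | C=C1CC[C@H](C)C(C)(C)[C@@H]1/C=C/[Zr](Cl)(C1C=CC=C1)C1C=CC=C1 | intermediate (not isolated)
36 | ethyl (2Z)-2-[(2R,3S,4S)-2-{3-[(tert-butyldiphenylsilyl)oxy]propyl}-4-hydroxy-3,4-dimethyl-3-{(3E,5E)-4-methyl-6-[(1R,3S)-2,2,3-trimethyl-6-methylidenecyclohexyl]hexa-3,5-dien-1-yl}cyclohexylidene]propanoate | C=C1CC[C@H](C)C(C)(C)[C@@H]1/C=C/C(C)=C/CC[C@@]1(C)[C@H](CCCO[Si](c2ccccc2)(c2ccccc2)C(C)(C)C)/C(=C(/C)C(=O)OCC)CC[C@]1(C)O | intermediate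
37 | (2Z)-2-[(2R,3S,4S)-2-{3-[(tert-butyldiphenylsilyl)oxy]propyl}-4-hydroxy-3,4-dimethyl-3-{(3E,5E)-4-methyl-6-[(1R,3S)-2,2,3-trimethyl-6-methylidenecyclohexyl]hexa-3,5-dien-1-yl}cyclohexylidene]propan-1-ol | C=C1CC[C@H](C)C(C)(C)[C@@H]1/C=C/C(C)=C/CC[C@@]1(C)[C@H](CCCO[Si](c2ccccc2)(c2ccccc2)C(C)(C)C)/C(=C(/C)CO)CC[C@]1(C)O | intermediate
38 | (2Z)-2-[(2R,3S,4S)-2-{3-[(tert-butyldiphenylsilyl)oxy]propyl}-4-hydroxy-3,4-dimethyl-3-{(3E,5E)-4-methyl-6-[(1R,3S)-2,2,3-trimethyl-6-methylidenecyclohexyl]hexa-3,5-dien-1-yl}cyclohexylidene]propanal | C=C1CC[C@H](C)C(C)(C)[C@@H]1/C=C/C(C)=C/CC[C@@]1(C)[C@H](CCCO[Si](c2ccccc2)(c2ccccc2)C(C)(C)C)/C(=C(/C)C=O)CC[C@]1(C)O | intermediate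
39 | (2Z)-2-[(2R,3S,4S)-4-hydroxy-2-(3-hydroxypropyl)-3,4-dimethyl-3-{(3E,5E)-4-methyl-6-[(1R,3S)-2,2,3-trimethyl-6-methylidenecyclohexyl]hexa-3,5-dien-1-yl}cyclohexylidene]propanal | C=C1CC[C@H](C)C(C)(C)[C@@H]1/C=C/C(C)=C/CC[C@@]1(C)[C@H](CCCO)/C(=C(/C)C=O)CC[C@]1(C)O | target

**Count and risks**

Total: 25 steps. Longest linear sequence: 17 steps (steps 9–25, from (S)-but-3-yn-2-ol).

Steps most likely to fail:

1. Step 20 (key step). The closure may suffer from poor facial selectivity at C10 (the bulky samarium alkoxide may prefer the equatorial position) or from protonation of the organosamarium before ring closure. Fallback: close the same bond by a ketyl–aldehyde coupling. It sets out from 27. Dess–Martin periodinane gives keto aldehyde F1. SmI2 in THF/t-BuOH couples the C9 aldehyde with the C10 ketone through a chelated samarium diolate to cis-diol F2. PhOC(S)Cl/pyridine acylates only the secondary hydroxyl, giving O-phenyl thiocarbonate F3, and Bu3SnH/AIBN (Barton–McCombie deoxygenation) removes it. The route is rejoined at 32.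

2. Step 14. Enol tosylation of the very hindered keto ester may give poor E/Z selectivity, and the tosylate may couple slowly in step 15. Fallback: build the tetrasubstituted alkene by syn-carbocupration. It sets out from 22. BH3·SMe2 gives primary alcohol F4, Dess–Martin oxidation gives aldehyde F5, and the Ohira–Bestmann reagent (dimethyl (1-diazo-2-oxopropyl)phosphonate, K2CO3, MeOH) gives terminal alkyne F6. n-BuLi then ClCO2Et gives ynoate F7. The cuprate from BrMgCH2CH(OCH2CH2O) and CuBr·SMe2 adds syn at −78 °C, and trapping the alkenylcopper with MeI places methyl cis to the new CH2 group. The route is rejoined at 26.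

3. Step 12. The boron-mediated rearrangement may be slow, or its facial selectivity low, at the hindered C11 terminus. Fallback: hand absolute control to a separation. It sets out from 20. LiN(i-Pr)2 then Me3SiCl/Et3N in THF at −78 °C gives E(O)-silyl ketene acetal F8, which rearranges on warming to trimethylsilyl ester F9. Mild hydrolysis gives 22 together with its facial isomer, acid F10. The two are diastereomers because of the (S)-C10 centre and are separated by chromatography. The route continues at 22.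

**Further compounds**

F1 | step 20 | ethyl (2Z,4R,5S)-4-{3-[(tert-butyldiphenylsilyl)oxy]propyl}-5-ethenyl-2,5-dimethyl-6-oxo-3-(2-oxoethyl)hept-2-enoate | CC(=O)[C@@](C)(C=C)[C@H](CCCO[Si](c1ccccc1)(c1ccccc1)C(C)(C)C)/C(CC=O)=C(/C)C(=O)OCC
F2 | step 20 | ethyl (2Z)-2-[(2R,3S,4R,5S)-2-{3-[(tert-butyldiphenylsilyl)oxy]propyl}-3-ethenyl-4,5-dihydroxy-3,4-dimethylcyclohexylidene]propanoate | C=C[C@@]1(C)[C@H](CCCO[Si](c2ccccc2)(c2ccccc2)C(C)(C)C)/C(=C(/C)C(=O)OCC)C[C@H](O)[C@]1(C)O
F3 | step 20 | ethyl (2Z)-2-[(2R,3S,4R,5S)-2-{3-[(tert-butyldiphenylsilyl)oxy]propyl}-3-ethenyl-4-hydroxy-3,4-dimethyl-5-[(phenoxycarbonothioyl)oxy]cyclohexylidene]propanoate | C=C[C@@]1(C)[C@H](CCCO[Si](c2ccccc2)(c2ccccc2)C(C)(C)C)/C(=C(/C)C(=O)OCC)C[C@H](OC(=S)Oc2ccccc2)[C@]1(C)O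
F4 | step 14 | (2S,3S,4S)-2-{3-[(tert-butyldiphenylsilyl)oxy]propyl}-3-ethenyl-3-methyl-4-[(triethylsilyl)oxy]pentan-1-ol | C[C@H](O[Si](CC)(CC)CC)[C@@](C)(C=C)[C@H](CCCO[Si](c1ccccc1)(c1ccccc1)C(C)(C)C)CO
F5 | step 14 | (2S,3S,4S)-2-{3-[(tert-butyldiphenylsilyl)oxy]propyl}-3-ethenyl-3-methyl-4-[(triethylsilyl)oxy]pentanal | C[C@H](O[Si](CC)(CC)CC)[C@@](C)(C=C)[C@H](CCCO[Si](c1ccccc1)(c1ccccc1)C(C)(C)C)C=O
F6 | step 14 | tert-butyl{[(4R,5S,6S)-5-ethenyl-4-ethynyl-5-methyl-6-[(triethylsilyl)oxy]heptyl]oxy}diphenylsilane | C[C@H](O[Si](CC)(CC)CC)[C@@](C)(C=C)[C@H](CCCO[Si](c1ccccc1)(c1ccccc1)C(C)(C)C)C#C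
F7 | step 14 | ethyl (4R,5S,6S)-4-{3-[(tert-butyldiphenylsilyl)oxy]propyl}-5-ethenyl-5-methyl-6-[(triethylsilyl)oxy]hept-2-ynoate | C[C@H](O[Si](CC)(CC)CC)[C@@](C)(C=C)[C@H](CCCO[Si](c1ccccc1)(c1ccccc1)C(C)(C)C)C#CC(=O)OCC
F8 | step 12 | E(O)-trimethylsilyl ketene acetal of 20 (alkyl chain anti to O–Si) | C[C@H](O[Si](CC)(CC)CC)/C(C)=C/CO/C(O[Si](C)(C)C)=C\CCCO[Si](c1ccccc1)(c1ccccc1)C(C)(C)C
F9 | step 12 | trimethylsilyl (2S,3S,4S)-2-{3-[(tert-butyldiphenylsilyl)oxy]propyl}-3-ethenyl-3-methyl-4-[(triethylsilyl)oxy]pentanoate | C[C@H](O[Si](CC)(CC)CC)[C@@](C)(C=C)[C@H](CCCO[Si](c1ccccc1)(c1ccccc1)C(C)(C)C)C(=O)O[Si](C)(C)C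
F10 | step 12 | (2R,3R,4S)-2-{3-[(tert-butyldiphenylsilyl)oxy]propyl}-3-ethenyl-3-methyl-4-[(triethylsilyl)oxy]pentanoic acid | C[C@H](O[Si](CC)(CC)CC)[C@](C)(C=C)[C@@H](CCCO[Si](c1ccccc1)(c1ccccc1)C(C)(C)C)C(=O)O
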